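**Plan**
- Retrosynthesis cuts the triene at its trans CH=CH (Julia–Kocienski) and at the C=CH2 carbon (ketone methylenation), then cuts the cyclopentane C2–C(side chain) and C1–O bonds together.
- Enabling feature: on the cyclopentane the carbinol CH next to the spiro carbon (C1) and the adjacent CH carrying the C(=CH2) carbon (C2) are cis. This is a masked β-hydroxy ketone, i.e. an isoxazoline laid across the C1=C2 bond of a spiro cyclopentene by one nitrile oxide cycloaddition.
- Forward order: cyclohexane from (S)-carvone (tertiary carbinol, hydroxypropyl arm, one-carbon homologation), ring alkylidene, quaternary spiro carbon by aldehyde allylation, cyclopentene by hydroacylation and enol triflate reduction, isoxazoline, side chain, unmasking.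
- Ring stereochemistry: the carvone centre sets the carbinol (trans epoxide) and the arm (trans alkylation) and is then destroyed; these two centres steer the allylation at the spiro carbon and the face of the cycloaddition, whose suprafacial course fixes the cis C1/C2 pair.
- Alkene geometry: ring alkylidene from chromium-catalysed 1,4-hydrogenation of an s-cis diene, side-chain trisubstituted alkene from syn-carbocupration, disubstituted alkene from the Julia–Kocienski step.

Key step: step 21

Remark: centres and geometries that are erased later (carbinol of 3; C1 of 11–16 and 21–23; hydroperoxide carbon of 12; enol ether of 10) are carried as mixtures and left undefined in the SMILES; monocyclic intermediates keep carvone numbering (C1 former carbonyl carbon, C2 methyl carbinol carbon), spiro compounds are numbered as spiro[4.5]decane (C1 carbinol CH, C2 CH bearing the side chain, C5 spiro carbon, C6 methyl carbinol, C9 alkylidene carbon, C10 CH bearing the arm); TES = triethylsilyl, TBS = tert-butyldimethylsilyl, TBDPS = tert-butyldiphenylsilyl, PT = 1-phenyl-1H-tetrazol-5-yl.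

**Route**

Step 1
Reactants: 1 (S)-carvone
Product: 2 trans-carvone epoxide (1S,4S,6S)-1-methyl-4-(prop-1-en-2-yl)-7-oxabicyclo[4.1.0]heptan-2-one
Conditions: H2O2 (30% aq), NaOH (cat.), MeOH, 0 °C
Reagents that add atoms: hydrogen peroxide, OO
Why: Weitz–Scheffer nucleophilic epoxidation; hydroperoxide adds to the enone β-carbon anti to the C5 isopropenyl group, so the oxirane oxygen (the future tertiary carbinol oxygen) is set trans to it.

Step 2
Reactants: 2 trans-carvone epoxide
Product: 3 (1S,4S)-1-methyl-4-(prop-1-en-2-yl)cyclohexane-1,2-diol (C2 epimers)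
Conditions: LiAlH4, THF, 0 °C to rt
Reagents that add atoms: none
Why: hydride reduces the ketone and opens the trisubstituted epoxide by SN2 attack at its less substituted carbon, so the tertiary C–O bond keeps its configuration; the secondary carbinol mixture is removed in step 3.

Step 3
Reactants: 3 diol
Product: 4 (2S,5S)-2-hydroxy-2-methyl-5-(prop-1-en-2-yl)cyclohexan-1-one
Conditions: IBX, EtOAc, 75 °C
Reagents that add atoms: none
Why: IBX oxidises the secondary alcohol of a 1,2-diol to the α-hydroxy ketone without glycol cleavage, and the tertiary alcohol cannot be oxidised.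

Step 4
Reactants: 4 hydroxy ketone
Product: 5 (2S,5S)-2-methyl-5-(prop-1-en-2-yl)-2-(triethylsilyloxy)cyclohexan-1-one
Conditions: Et3SiOTf, 2,6-lutidine, CH2Cl2, −78 to 0 °C
Reagents that add atoms: triethylsilyl trifluoromethanesulfonate, CC[Si](CC)(CC)OS(=O)(=O)C(F)(F)F
Why: silyl triflate/lutidine silylation of a hindered tertiary alcohol, needed so that base in step 5 forms only the ketone enolate.

Step 5
Reactants: 5 silyloxy ketone; 6 allyl bromide
Product: 7 (2S,5S,6R)-6-allyl-2-methyl-5-(prop-1-en-2-yl)-2-(triethylsilyloxy)cyclohexan-1-one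
Conditions: LiN(i-Pr)2, THF, −78 °C; then 6, −78 to −20 °C
Reagents that add atoms: none
Why: the kinetic enolate can form only toward C6 (C2 is quaternary) and is allylated anti to the adjacent C5 isopropenyl group (ketone enolate alkylation), which places the allyl group cis to the C2 silyloxy group.

Step 6
Reactants: 7 allyl ketone
Product: 8 (2S,5S,6R)-6-(3-hydroxypropyl)-2-methyl-5-(prop-1-en-2-yl)-2-(triethylsilyloxy)cyclohexan-1-one
Conditions: Sia2BH (from BH3·SMe2 and 2-methylbut-2-ene), THF, 0 °C; then NaOH, H2O2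
Reagents that add atoms: hydrogen peroxide, OO
Why: Brown hydroboration–oxidation; the bulky dialkylborane adds anti-Markovnikov to the monosubstituted alkene far faster than to the 1,1-disubstituted isopropenyl group or the hindered ketone.

Step 7
Reactants: 8 hydroxypropyl ketone
Product: 9 (2S,5S,6R)-6-[3-(tert-butyldiphenylsilyloxy)propyl]-2-methyl-5-(prop-1-en-2-yl)-2-(triethylsilyloxy)cyclohexan-1-one
Conditions: t-BuPh2SiCl, imidazole, DMF, rt
Reagents that add atoms: tert-butyl(chloro)diphenylsilane, CC(C)(C)[Si](Cl)(c1ccccc1)c1ccccc1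
Why: standard silylation of the primary alcohol; the TBDPS ether is chosen to survive the acidic acetal steps 8 and 16.

Step 8
Reactants: 9 TBDPS-protected ketone
Product: 11 dimethyl acetal of the one-carbon homologated aldehyde (C1 epimers), via methyl enol ether 10 (not isolated)
Conditions: MeOCH2PPh3Cl, KN(SiMe3)2, THF, 0 to 60 °C; then MeOH, PPTS (cat.), rt
Reagents that add atoms: (methoxymethyl)triphenylphosphonium chloride, COC[P+](c1ccccc1)(c1ccccc1)c1ccccc1.[Cl-]; methanol, CO
Why: Wittig methoxymethylenation adds the one-carbon unit to the hindered ketone, and acid-catalysed addition of methanol to the enol ether stores the aldehyde as an acetal that is inert to ozone and strong base; the new C1–H centre is erased in step 17.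

Step 9
Reactants: 11 dimethyl acetal
Product: 13 C5 acetate (acetoxy in place of isopropenyl), via methoxy hydroperoxide 12 (not isolated)
Conditions: O3, CH2Cl2/MeOH, −78 °C; then Ac2O, Et3N, DMAP (cat.), 0 °C to rt
Reagents that add atoms: ozone, [O-][O+]=O; methanol, CO
Why: ozonolysis in methanol traps the carbonyl oxide as the α-methoxy hydroperoxide, whose acetylation triggers the Criegee rearrangement; C5 migrates to oxygen with retention, so the isopropenyl group is exchanged for an acetoxy group.

Step 10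
Reactants: 13 C5 acetate
Product: 14 C5 alcohol
Conditions: K2CO3 (cat.), MeOH, rt
Reagents that add atoms: none
Why: base-catalysed transesterification removes the acetate; acetal and silyl ethers are stable to it.

Step 11
Reactants: 14 C5 alcohol
Product: 15 C5 ketone
Conditions: IBX, EtOAc, 75 °C
Reagents that add atoms: none
Why: neutral oxidation of the secondary alcohol; with C1 no longer a carbonyl carbon no β-dicarbonyl arises, so the C6 centre between them is not labilised.

Step 12
Reactants: 15 C5 ketone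
Product: 16 cyclohex-4-en-5-yl triflate
Conditions: KN(SiMe3)2, THF, −78 °C; then PhNTf2, −78 to 0 °C
Reagents that add atoms: N-phenylbis(trifluoromethanesulfonimide), O=S(=O)(N(c1ccccc1)S(=O)(=O)C(F)(F)F)C(F)(F)F
Why: kinetic deprotonation occurs at the unhindered C4 methylene and not at the tertiary C6–H, and O-triflation of that enolate fixes the ring double bond on the side away from the arm.

Step 13
Reactants: 17 2-bromoprop-2-en-1-ol
Product: 18 tert-butyl[(2-bromoprop-2-en-1-yl)oxy]diphenylsilane
Conditions: t-BuPh2SiCl, imidazole, CH2Cl2, rt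
Reagents that add atoms: tert-butyl(chloro)diphenylsilane, CC(C)(C)[Si](Cl)(c1ccccc1)c1ccccc1
Why: standard silylation of a primary allylic alcohol.

Step 14
Reactants: 16 enol triflate; 18 bromoallyl silyl ether
Product: 21 2,3-disubstituted diene acetal, via alkenyllithium 19 (not isolated), via alkenylzinc bromide 20 (not isolated)
Conditions: 18, t-BuLi, Et2O, −78 °C; ZnBr2, THF, −78 to 0 °C; then 16, Pd(PPh3)4 (5 mol%), THF, 50 °C
Reagents that add atoms: none
Why: bromine–lithium exchange, transmetalation to zinc and palladium-catalysed Negishi coupling of the alkenylzinc with the alkenyl triflate join the two sp2 carbons without moving either double bond.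

Step 15
Reactants: 21 diene acetal
Product: 22 (Z)-alkylidene acetal (silyloxymethyl cis to C6 and methyl cis to C4)
Conditions: (naphthalene)Cr(CO)3 (20 mol%), H2 (50 atm), THF, 45 °C
Reagents that add atoms: none
Why: arene-chromium-tricarbonyl-catalysed 1,4-hydrogenation; the diene binds chromium in its s-cis form and the two hydrogens go to its termini (the methylene and C4), so the new tetrasubstituted alkene necessarily has methyl cis to C4 and the silyloxymethyl group cis to C6.

Step 16
Reactants: 22 (Z)-alkylidene acetal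
Product: 23 aldehyde (C1 epimers)
Conditions: PPTS, THF/H2O, 50 °C
Reagents that add atoms: water, O
Why: mild acid hydrolysis of the dimethyl acetal; the TBDPS ethers and the hindered tertiary TES ether should tolerate PPTS in aqueous THF.

Step 17
Reactants: 23 aldehyde; 6 allyl bromide
Product: 24 α-allyl aldehyde (quaternary C1 with formyl cis to the C6 arm and the C2 silyloxy group)
Conditions: KH, THF, 0 °C; then 6, −78 to 0 °C
Reagents that add atoms: none
Why: C-allylation of the potassium enolate of an α-branched aldehyde; allylic strain from the C5 alkylidene and the enolate holds the C6 arm axial, the C2 silyloxy group is axial on the same face, so allyl bromide enters from the opposite face and sets the spiro stereocentre.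

Step 18
Reactants: 24 α-allyl aldehyde
Product: 25 spiro[4.5]decan-1-one
Conditions: [Rh(dppe)]ClO4 (5 mol%), CH2Cl2, rt
Reagents that add atoms: none
Why: rhodium-catalysed intramolecular hydroacylation of a 2,2-disubstituted pent-4-enal; the acyl rhodium hydride adds across the terminal alkene and closes the cyclopentanone without touching the quaternary centre.

Step 19
Reactants: 25 spiro ketone
Product: 26 spiro[4.5]dec-1-en-1-yl triflate
Conditions: KN(SiMe3)2, THF, −78 °C; then PhNTf2, −78 to 0 °C
Reagents that add atoms: N-phenylbis(trifluoromethanesulfonimide), O=S(=O)(N(c1ccccc1)S(=O)(=O)C(F)(F)F)C(F)(F)F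
Why: the ketone can enolise only toward the C2 methylene (C5 is quaternary), so enolate O-triflation is regiodefined.

Step 20
Reactants: 26 enol triflate
Product: 27 spiro[4.5]dec-1-ene (key precursor)
Conditions: Pd(OAc)2 (5 mol%), PPh3, HCO2H, Bu3N, DMF, 60 °C
Reagents that add atoms: none
Why: palladium-catalysed formate reduction of an enol triflate replaces the triflate by hydrogen and leaves the cis-disubstituted C1=C2 alkene in place.

Step 21
Reactants: 27 spiro cyclopentene; 28 ethyl 2-chloro-2-(hydroxyimino)acetate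
Product: 30 cis-fused isoxazoline ethyl ester (oxygen on C1 and ester-bearing carbon on C2), via ethoxycarbonylformonitrile oxide 29 (not isolated)
Conditions: 28 (3 equiv, added over 12 h), NaHCO3, EtOAc, rt
Reagents that add atoms: none
Why: Bicarbonate removes HCl from 28 to give nitrile oxide 29, which adds to the cyclopentene in a concerted suprafacial [3+2] cycloaddition, the closest known type being additions of ester-substituted nitrile oxides to cycloalkenes (Huisgen nitrile oxide–alkene cycloaddition). The isoxazoline ring closes by intermolecular (3+2) annulation in which the C2–C and C1–O bonds form in the same step, so it is necessarily cis-fused to the cyclopentane. C1 and C2 are the new stereocentres: their cis relationship follows from suprafacial addition, and their absolute sense from approach on the cyclopentene face turned toward the C10 methine, away from the fully substituted C6 (methyl and silyloxy) on the other side of the spiro carbon. The required regioselectivity (oxygen to the neopentyl C1, the ester-bearing dipole carbon to the unhindered C2) is secured by the adjacent quaternary spiro centre, which keeps the substituted end of the dipole away. Chemoselectivity is secured because the only other alkene is tetrasubstituted and inert to nitrile oxides, and slow generation of the dipole in excess limits its dimerisation.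

Step 22
Reactants: 30 isoxazoline ester
Product: 31 isoxazoline-3-carbaldehyde
Conditions: i-Bu2AlH (1.1 equiv), CH2Cl2, −78 °C
Reagents that add atoms: none
Why: partial reduction of the ester activated by the adjacent C=N stops at the aldehyde through the low-temperature aluminium hemiacetal; N–O bond and silyl ethers are untouched.

Step 23
Reactants: 32 tert-butyldimethyl(prop-2-yn-1-yloxy)silane
Product: 33 methyl 4-(tert-butyldimethylsilyloxy)but-2-ynoate
Conditions: n-BuLi, THF, −78 °C; then ClCO2Me
Reagents that add atoms: methyl chloroformate, COC(=O)Cl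
Why: acylation of the lithium acetylide with a chloroformate.

Step 24
Reactants: 33 ynoate; 34 5-bromo-2-methylpent-2-ene
Product: 37 methyl (2Z)-3-[(tert-butyldimethylsilyloxy)methyl]-7-methylocta-2,6-dienoate, via homoprenylmagnesium bromide 35 (not isolated), via homoprenylcopper 36 (not isolated)
Conditions: 34, Mg, THF; CuBr·SMe2, THF, −78 °C; then 33, −78 °C; NH4Cl (aq)
Reagents that add atoms: none
Why: syn-carbocupration of the ynoate at low temperature and protonation of the alkenylcopper with retention place the ester and the silyloxymethyl group cis.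

Step 25
Reactants: 37 (Z)-enoate
Product: 38 (2Z)-3-[(tert-butyldimethylsilyloxy)methyl]-7-methylocta-2,6-dien-1-ol
Conditions: i-Bu2AlH (2.2 equiv), CH2Cl2, −78 °C
Reagents that add atoms: none
Why: 1,2-reduction of the enoate to the allylic alcohol without change of alkene geometry.

Step 26
Reactants: 38 allylic alcohol
Product: 39 PT sulfide
Conditions: 1-phenyl-1H-tetrazole-5-thiol, PPh3, DIAD, THF, 0 °C
Reagents that add atoms: 1-phenyl-1H-tetrazole-5-thiol, Sc1nnnn1-c1ccccc1
Why: Mitsunobu thioetherification, SN2 at the primary allylic carbon.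

Step 27
Reactants: 39 PT sulfide
Product: 40 PT sulfone
Conditions: H2O2 (30% aq), (NH4)6Mo7O24·4H2O (cat.), EtOH, 0 °C to rt
Reagents that add atoms: hydrogen peroxide, OO
Why: molybdate-catalysed peroxide oxidation takes the sulfide to the sulfone and leaves the trisubstituted alkenes and the TBS ether alone.

Step 28
Reactants: 31 isoxazoline aldehyde; 40 PT sulfone
Product: 41 (E,Z)-dienyl isoxazoline with TBS-protected side chain
Conditions: KN(SiMe3)2 added to 31 and 40, DME, −60 °C to rt
Reagents that add atoms: none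
Why: Julia–Kocienski olefination; the sulfonyl carbanion adds to the non-enolisable aldehyde, and Smiles rearrangement with loss of SO2 and tetrazolate gives the disubstituted alkene, E being expected for PT sulfones with a potassium base in DME; the silyl ether is too poor a leaving group for 1,4-elimination.

Step 29
Reactants: 41 TBS-protected dienyl isoxazoline
Product: 42 primary allylic alcohol
Conditions: PPTS, MeOH, 0 °C to rt
Reagents that add atoms: none
Why: mild acid methanolysis removes the unhindered primary allylic TBS ether, while the primary TBDPS ethers and the tertiary TES ether buried beside the spiro carbon should react much more slowly.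

Step 30
Reactants: 42 allylic alcohol
Product: 43 allylic acetate
Conditions: Ac2O, pyridine, DMAP (cat.), CH2Cl2, 0 °C
Reagents that add atoms: acetic anhydride, CC(=O)OC(C)=O
Why: acetylation of the only free hydroxyl group.

Step 31
Reactants: 43 acetoxy dienyl isoxazoline
Product: 44 cis-β-hydroxy dienyl ketone
Conditions: Mo(CO)6, MeCN/H2O, 80 °C
Reagents that add atoms: water, O
Why: Mo(CO)6-mediated reductive N–O cleavage and hydrolysis of the resulting β-hydroxy imine unmask the β-hydroxy ketone under neutral conditions, so the cis C1/C2 relationship, the alkenes and the acetate are kept.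

Step 32
Reactants: 44 β-hydroxy ketone
Product: 45 cross-conjugated triene (two TBDPS ethers and tertiary TES ether retained)
Conditions: Zn, CH2Br2, TiCl4, THF/CH2Cl2, 0 °C to rt
Reagents that add atoms: dibromomethane, BrCBr
Why: Takai–Lombardo methylenation is non-basic, so the β-hydroxy ketone neither epimerises at C2 nor suffers retro-aldol cleavage or dehydration, and the acetate is not attacked.

Step 33
Reactants: 45 silylated triene
Product: 46 tetraol acetate
Conditions: Bu4NF, AcOH, THF, 0 °C to rt
Reagents that add atoms: none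
Why: fluoride-mediated cleavage of the TBDPS and TES ethers, buffered with acetic acid to protect the allylic acetate.

Step 34
Reactants: 46 tetraol acetate
Product: 47 CNP0205332.1
Conditions: MnO2, CH2Cl2, rt
Reagents that add atoms: none
Why: MnO2 oxidises only the allylic primary alcohol, with retention of alkene geometry; the saturated primary, the secondary homoallylic and the tertiary alcohols are not oxidised.

**Compound list**

1 | (S)-carvone | CC1=CC[C@@H](CC1=O)C(C)=C | starting material
2 | (1S,4S,6S)-1-methyl-4-(prop-1-en-2-yl)-7-oxabicyclo[4.1.0]heptan-2-one (oxirane trans to isopropenyl) | O=C1C[C@@H](C(C)=C)C[C@@H]2O[C@]12C | intermediate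
3 | (1S,4S)-1-methyl-4-(prop-1-en-2-yl)cyclohexane-1,2-diol, C2 epimers | OC1C[C@@H](C(C)=C)CC[C@]1(C)O | intermediate
4 | (2S,5S)-2-hydroxy-2-methyl-5-(prop-1-en-2-yl)cyclohexan-1-one | O=C1C[C@@H](C(C)=C)CC[C@]1(C)O | intermediate
5 | (2S,5S)-2-methyl-5-(prop-1-en-2-yl)-2-(triethylsilyloxy)cyclohexan-1-one | O=C1C[C@@H](C(C)=C)CC[C@]1(C)O[Si](CC)(CC)CC | intermediate
6 | allyl bromide | C=CCBr | starting material
7 | (2S,5S,6R)-6-allyl-2-methyl-5-(prop-1-en-2-yl)-2-(triethylsilyloxy)cyclohexan-1-one | O=C1[C@H](CC=C)[C@@H](C(C)=C)CC[C@]1(C)O[Si](CC)(CC)CC | intermediate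
8 | (2S,5S,6R)-6-(3-hydroxypropyl)-2-methyl-5-(prop-1-en-2-yl)-2-(triethylsilyloxy)cyclohexan-1-one | O=C1[C@H](CCCO)[C@@H](C(C)=C)CC[C@]1(C)O[Si](CC)(CC)CC | intermediate
9 | (2S,5S,6R)-6-[3-(tert-butyldiphenylsilyloxy)propyl]-2-methyl-5-(prop-1-en-2-yl)-2-(triethylsilyloxy)cyclohexan-1-one | O=C1[C@H](CCCO[Si](c2ccccc2)(c2ccccc2)C(C)(C)C)[C@@H](C(C)=C)CC[C@]1(C)O[Si](CC)(CC)CC | intermediate
10 | methyl enol ether: 1-(methoxymethylidene) analogue of 9, E/Z mixture | COC=C1[C@H](CCCO[Si](c2ccccc2)(c2ccccc2)C(C)(C)C)[C@@H](C(C)=C)CC[C@]1(C)O[Si](CC)(CC)CC | intermediate (not isolated)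
11 | dimethyl acetal: 1-(dimethoxymethyl)-2-methyl-5-(prop-1-en-2-yl)-6-[3-(TBDPS-oxy)propyl]-2-(TES-oxy)cyclohexane, C1 epimers, other centres as in 9 | COC(OC)C1[C@H](CCCO[Si](c2ccccc2)(c2ccccc2)C(C)(C)C)[C@@H](C(C)=C)CC[C@]1(C)O[Si](CC)(CC)CC | intermediate
12 | α-methoxy hydroperoxide: 5-(1-hydroperoxy-1-methoxyethyl) analogue of 11 | COC(OC)C1[C@H](CCCO[Si](c2ccccc2)(c2ccccc2)C(C)(C)C)[C@@H](C(C)(OC)OO)CC[C@]1(C)O[Si](CC)(CC)CC | intermediate (not isolated)
13 | C5 acetate: 5-acetoxy-1-(dimethoxymethyl)-2-methyl-6-[3-(TBDPS-oxy)propyl]-2-(TES-oxy)cyclohexane, acetoxy trans to the C6 chain | COC(OC)C1[C@H](CCCO[Si](c2ccccc2)(c2ccccc2)C(C)(C)C)[C@@H](OC(C)=O)CC[C@]1(C)O[Si](CC)(CC)CC | intermediate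
14 | C5 alcohol corresponding to 13 | COC(OC)C1[C@H](CCCO[Si](c2ccccc2)(c2ccccc2)C(C)(C)C)[C@@H](O)CC[C@]1(C)O[Si](CC)(CC)CC | intermediate
15 | C5 ketone: 1-(dimethoxymethyl)-2-methyl-6-[3-(TBDPS-oxy)propyl]-2-(TES-oxy)cyclohexan-5-one | COC(OC)C1[C@H](CCCO[Si](c2ccccc2)(c2ccccc2)C(C)(C)C)C(=O)CC[C@]1(C)O[Si](CC)(CC)CC | intermediate
16 | enol triflate: C4=C5 alkene with OTf on C5 | COC(OC)C1[C@H](CCCO[Si](c2ccccc2)(c2ccccc2)C(C)(C)C)C(OS(=O)(=O)C(F)(F)F)=CC[C@]1(C)O[Si](CC)(CC)CC | intermediate
17 | 2-bromoprop-2-en-1-ol | OCC(Br)=C | starting material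
18 | tert-butyl[(2-bromoprop-2-en-1-yl)oxy]diphenylsilane | C=C(Br)CO[Si](c1ccccc1)(c1ccccc1)C(C)(C)C | intermediate
19 | [3-(TBDPS-oxy)prop-1-en-2-yl]lithium | [Li]C(=C)CO[Si](c1ccccc1)(c1ccccc1)C(C)(C)C | intermediate (not isolated)
20 | [3-(TBDPS-oxy)prop-1-en-2-yl]zinc bromide | Br[Zn]C(=C)CO[Si](c1ccccc1)(c1ccccc1)C(C)(C)C | intermediate (not isolated)
21 | diene: 5-[3-(TBDPS-oxy)prop-1-en-2-yl]cyclohex-4-ene acetal | COC(OC)C1[C@H](CCCO[Si](c2ccccc2)(c2ccccc2)C(C)(C)C)C(C(=C)CO[Si](c2ccccc2)(c2ccccc2)C(C)(C)C)=CC[C@]1(C)O[Si](CC)(CC)CC | intermediate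
22 | (Z)-alkylidene acetal: 5-[1-(TBDPS-oxy)propan-2-ylidene], CH2O cis to C6, methyl cis to C4 | COC(OC)C1[C@H](CCCO[Si](c2ccccc2)(c2ccccc2)C(C)(C)C)/C(=C(/C)CO[Si](c2ccccc2)(c2ccccc2)C(C)(C)C)CC[C@]1(C)O[Si](CC)(CC)CC | intermediate
23 | aldehyde: cyclohexane-1-carbaldehyde corresponding to 22, C1 epimers | O=CC1[C@H](CCCO[Si](c2ccccc2)(c2ccccc2)C(C)(C)C)/C(=C(/C)CO[Si](c2ccccc2)(c2ccccc2)C(C)(C)C)CC[C@]1(C)O[Si](CC)(CC)CC | intermediate
24 | 1-allylcyclohexane-1-carbaldehyde: formyl cis to the C6 chain and to the C2 silyloxy group | C=CC[C@]1([C@H](CCCO[Si](c2ccccc2)(c2ccccc2)C(C)(C)C)/C(=C(/C)CO[Si](c2ccccc2)(c2ccccc2)C(C)(C)C)CC[C@]1(C)O[Si](CC)(CC)CC)C=O | intermediate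
25 | spiro ketone: 6-methyl-6-(TES-oxy)-10-[3-(TBDPS-oxy)propyl]-9-[(Z)-1-(TBDPS-oxy)propan-2-ylidene]spiro[4.5]decan-1-one | C1C[C@]2([C@H](CCCO[Si](c3ccccc3)(c3ccccc3)C(C)(C)C)/C(=C(/C)CO[Si](c3ccccc3)(c3ccccc3)C(C)(C)C)CC[C@]2(C)O[Si](CC)(CC)CC)C(=O)C1 | intermediate
26 | spiro[4.5]dec-1-en-1-yl triflate corresponding to 25 | C1C[C@]2([C@H](CCCO[Si](c3ccccc3)(c3ccccc3)C(C)(C)C)/C(=C(/C)CO[Si](c3ccccc3)(c3ccccc3)C(C)(C)C)CC[C@]2(C)O[Si](CC)(CC)CC)C(OS(=O)(=O)C(F)(F)F)=C1 | intermediate
27 | key precursor: 6-methyl-6-(TES-oxy)-10-[3-(TBDPS-oxy)propyl]-9-[(Z)-1-(TBDPS-oxy)propan-2-ylidene]spiro[4.5]dec-1-ene | C1C[C@]2([C@H](CCCO[Si](c3ccccc3)(c3ccccc3)C(C)(C)C)/C(=C(/C)CO[Si](c3ccccc3)(c3ccccc3)C(C)(C)C)CC[C@]2(C)O[Si](CC)(CC)CC)C=C1 | intermediate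
28 | ethyl 2-chloro-2-(hydroxyimino)acetate | CCOC(=O)C(Cl)=NO | starting material
29 | ethoxycarbonylformonitrile oxide | CCOC(=O)C#[N+][O-] | intermediate (not isolated)
30 | key product: isoxazoline ethyl ester cis-fused across C1–C2 of the spiro core (O on C1, ester-bearing carbon on C2, both on the face of the C10 methine) | CCOC(=O)C(=NO3)[C@@H]1CC[C@]2([C@H](CCCO[Si](c4ccccc4)(c4ccccc4)C(C)(C)C)/C(=C(/C)CO[Si](c4ccccc4)(c4ccccc4)C(C)(C)C)CC[C@]2(C)O[Si](CC)(CC)CC)[C@@H]13 | intermediate
31 | isoxazoline-3-carbaldehyde corresponding to 30 | O=CC(=NO3)[C@@H]1CC[C@]2([C@H](CCCO[Si](c4ccccc4)(c4ccccc4)C(C)(C)C)/C(=C(/C)CO[Si](c4ccccc4)(c4ccccc4)C(C)(C)C)CC[C@]2(C)O[Si](CC)(CC)CC)[C@@H]13 | intermediate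
32 | tert-butyldimethyl(prop-2-yn-1-yloxy)silane | C#CCO[Si](C)(C)C(C)(C)C | starting material
33 | methyl 4-(tert-butyldimethylsilyloxy)but-2-ynoate | COC(=O)C#CCO[Si](C)(C)C(C)(C)C | intermediate
34 | 5-bromo-2-methylpent-2-ene | CC(C)=CCCBr | starting material
35 | (4-methylpent-3-en-1-yl)magnesium bromide | CC(C)=CCC[Mg]Br | intermediate (not isolated)
36 | (4-methylpent-3-en-1-yl)copper | CC(C)=CCC[Cu] | intermediate (not isolated)
37 | methyl (2Z)-3-[(tert-butyldimethylsilyloxy)methyl]-7-methylocta-2,6-dienoate | COC(=O)/C=C(/CCC=C(C)C)CO[Si](C)(C)C(C)(C)C | intermediate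
38 | (2Z)-3-[(tert-butyldimethylsilyloxy)methyl]-7-methylocta-2,6-dien-1-ol | OC/C=C(/CCC=C(C)C)CO[Si](C)(C)C(C)(C)C | intermediate
39 | PT sulfide: 5-{[(2Z)-3-[(TBS-oxy)methyl]-7-methylocta-2,6-dien-1-yl]sulfanyl}-1-phenyl-1H-tetrazole | CC(C)=CCC/C(CO[Si](C)(C)C(C)(C)C)=C/CSc1nnnn1-c1ccccc1 | intermediate
40 | PT sulfone corresponding to 39 | CC(C)=CCC/C(CO[Si](C)(C)C(C)(C)C)=C/CS(=O)(=O)c1nnnn1-c1ccccc1 | intermediate
41 | 3-[(1E,3Z)-4-[(TBS-oxy)methyl]-8-methylnona-1,3,7-trien-1-yl]isoxazoline on the spiro core | O3N=C(/C=C/C=C(/CCC=C(C)C)CO[Si](C)(C)C(C)(C)C)[C@@H]1CC[C@]2([C@H](CCCO[Si](c4ccccc4)(c4ccccc4)C(C)(C)C)/C(=C(/C)CO[Si](c4ccccc4)(c4ccccc4)C(C)(C)C)CC[C@]2(C)O[Si](CC)(CC)CC)[C@@H]13 | intermediate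
42 | primary allylic alcohol obtained from 41 by loss of the TBS group | O3N=C(/C=C/C=C(/CCC=C(C)C)CO)[C@@H]1CC[C@]2([C@H](CCCO[Si](c4ccccc4)(c4ccccc4)C(C)(C)C)/C(=C(/C)CO[Si](c4ccccc4)(c4ccccc4)C(C)(C)C)CC[C@]2(C)O[Si](CC)(CC)CC)[C@@H]13 | intermediate
43 | allylic acetate of 42 | O3N=C(/C=C/C=C(/CCC=C(C)C)COC(C)=O)[C@@H]1CC[C@]2([C@H](CCCO[Si](c4ccccc4)(c4ccccc4)C(C)(C)C)/C(=C(/C)CO[Si](c4ccccc4)(c4ccccc4)C(C)(C)C)CC[C@]2(C)O[Si](CC)(CC)CC)[C@@H]13 | intermediate
44 | cis-β-hydroxy dienyl ketone: 1-hydroxy spiro[4.5]decane with the acyl group on C2 | O=C(/C=C/C=C(/CCC=C(C)C)COC(C)=O)[C@@H]1CC[C@]2([C@H](CCCO[Si](c3ccccc3)(c3ccccc3)C(C)(C)C)/C(=C(/C)CO[Si](c3ccccc3)(c3ccccc3)C(C)(C)C)CC[C@]2(C)O[Si](CC)(CC)CC)[C@@H]1O | intermediate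
45 | silylated target skeleton: cross-conjugated triene, C1 hydroxyl free, two TBDPS ethers, tertiary TES ether | C=C(/C=C/C=C(/CCC=C(C)C)COC(C)=O)[C@@H]1CC[C@]2([C@H](CCCO[Si](c3ccccc3)(c3ccccc3)C(C)(C)C)/C(=C(/C)CO[Si](c3ccccc3)(c3ccccc3)C(C)(C)C)CC[C@]2(C)O[Si](CC)(CC)CC)[C@@H]1O | intermediate
46 | tetraol acetate: allylic alcohol in place of the aldehyde of the target | C=C(/C=C/C=C(/CCC=C(C)C)COC(C)=O)[C@@H]1CC[C@]2([C@H](CCCO)/C(=C(/C)CO)CC[C@]2(C)O)[C@@H]1O | intermediate
47 | CNP0205332.1, (2Z,4E)-6-[(1R,2S,5S,6S,9Z,10R)-1,6-dihydroxy-10-(3-hydroxypropyl)-6-methyl-9-(1-oxopropan-2-ylidene)spiro[4.5]decan-2-yl]-2-(4-methylpent-3-en-1-yl)hepta-2,4,6-trien-1-yl acetate | C=C(/C=C/C=C(/CCC=C(C)C)COC(C)=O)[C@@H]1CC[C@]2([C@H](CCCO)/C(=C(/C)C=O)CC[C@]2(C)O)[C@@H]1O | target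

**Summary**

Total step count: 34. Longest linear sequence: 28 steps (steps 1–12, 14–22 and 28–34).

Steps most likely to fail:

1. Step 17 (allylation at the future spiro carbon). The enolate carbon is flanked by a quaternary and a tertiary centre, so O-allylation, attack from the wrong face or β-elimination of silanolate from the enolate may take over. Fallback: setting out from 23, O-allylation of the potassium enolate under dissociating conditions (KH, 18-crown-6, allyl tosylate, DMPU) would give the allyl enol ether F1; thermal Claisen rearrangement (toluene, 110 °C) then makes the same C–C bond intramolecularly on the face away from the arm and comes back to the route at 24.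

2. Step 15 (chromium-catalysed 1,4-hydrogenation). The crowded 2,3-disubstituted diene may not reach the s-cis chromium complex, or alkene migration may erode the geometry. Fallback: setting out from ketone 15, Horner–Wadsworth–Emmons olefination with triethyl 2-phosphonopropanoate (NaH, toluene, 80 °C) would give, after separation from its geometric isomer (which can be re-equilibrated with iodine and light), the (Z)-enoate F2; i-Bu2AlH reduction gives the allylic alcohol F3, and silylation (t-BuPh2SiCl, imidazole) comes back to the route at 22. Geometry then rests on separation instead of on the reaction.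

3. Step 21 (cycloaddition). Dimerisation of the nitrile oxide may outrun addition to the hindered alkene, or facial selectivity may be low. Fallback: setting out from 27, the trimethylsilyl nitronate of ethyl nitroacetate F4 (ethyl nitroacetate, Me3SiCl, Et3N), a dipole that does not dimerise and can be heated with the alkene for long periods, would add across C1=C2 under the same steric control to give the N-(trimethylsilyloxy)isoxazolidine F5; acid (TsOH) then eliminates trimethylsilanol and comes back to the route at 30. This answers the dimerisation problem only.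

Further compounds
F1 | step 17 | allyl enol ether of aldehyde 23 | C=CCOC=C1[C@H](CCCO[Si](c2ccccc2)(c2ccccc2)C(C)(C)C)/C(=C(/C)CO[Si](c2ccccc2)(c2ccccc2)C(C)(C)C)CC[C@]1(C)O[Si](CC)(CC)CC
F2 | step 15 | ethyl (Z)-2-(cyclohexylidene)propanoate with the ester cis to C6 (ethyl ester analogue of 22) | COC(OC)C1[C@H](CCCO[Si](c2ccccc2)(c2ccccc2)C(C)(C)C)/C(=C(/C)C(=O)OCC)CC[C@]1(C)O[Si](CC)(CC)CC
F3 | step 15 | allylic alcohol corresponding to 22 (free CH2OH on the alkylidene carbon) | COC(OC)C1[C@H](CCCO[Si](c2ccccc2)(c2ccccc2)C(C)(C)C)/C(=C(/C)CO)CC[C@]1(C)O[Si](CC)(CC)CC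
F4 | step 21 | trimethylsilyl nitronate of ethyl nitroacetate | CCOC(=O)C=[N+]([O-])O[Si](C)(C)C
F5 | step 21 | N-(trimethylsilyloxy)isoxazolidine ethyl ester cis-fused across C1–C2 of the spiro core | CCOC(=O)C(N(O3)O[Si](C)(C)C)[C@@H]1CC[C@]2([C@H](CCCO[Si](c4ccccc4)(c4ccccc4)C(C)(C)C)/C(=C(/C)CO[Si](c4ccccc4)(c4ccccc4)C(C)(C)C)CC[C@]2(C)O[Si](CC)(CC)CC)[C@@H]13
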